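Readings and results stem from a simulated flask for substances that don't exist.

Which flask, delta or alpha, holds more X at its own end, and how much does each hold?

| flask | J | Q | remark | time |
|---|---|---|---|---|
| cedar | 0.35 M | 0.41 M | run made earlier |  |
| birch | 0.38 M | 0.41 M | run made earlier |  |
| maple | 0.32 M | 0.41 M | run made earlier |  |
| delta | 0.41 M | 0.410 M |  | 6.0 h |
| alpha | 0.30 M | 0.410 M |  | 25 h |

| run | time / h | X / % | E / % |
|---|---|---|---|
| cedar | 0.500 | 66.2 | 1.9 |
| cedar | 0.833 | 77.5 | 4.5 |
| cedar | 1.50 | 81.4 | 8.7 |
| cedar | 3.00 | 79.8 | 17.8 |
| cedar | 6.00 | 63.7 | 34.1 |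
| birch | 0.500 | 65.4 | 1.6 |
| birch | 1.50 | 79.0 | 7.3 |
| birch | 3.00 | 76.9 | 17.4 |
| birch | 4.00 | 73.2 | 23.6 |
| birch | 6.00 | 62.8 | 32.7 |
| maple | 0.500 | 68.9 | 1.2 |
| maple | 1.50 | 83.1 | 8.8 |
| maple | 3.00 | 80.2 | 17.7 |
| maple | 4.00 | 74.3 | 24.0 |
| maple | 6.00 | 63.6 | 33.2 |

(standard deviation of a reading: 0.5 percentage points)

- the winner by amount of X, in percent of the J charged; "neither" if no more than 2 percentage points parts them (delta / alpha / neither)
- how much X is there at the end, in percent of the J charged: delta
- how much X is there at the end, in percent of the J charged: alpha



In the earlier runs J and Q make X quickly, and X then passes into E. So I compare two rates at one moment: X made from J and Q, and X lost to E. Above one, their quotient means X climbs; below one, X falls. Cedar gives me both rates. Between its last two readings X falls with a constant κ = 0.0751 h⁻¹, a net figure read from the run. Reckoned by balance from the readings of X and E, J at cedar's first reading stands near 0.112 M and Q near 0.172 M. Second-order making then gives p = 3.72 h⁻¹, the rate constant times delta's charge.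

Time is the first setting. Delta has equal charges, so J and Q fall together, and the share of J left after time t is f, one over one plus pt: 4.29% at 6.0 h. Of what cedar reads as X and E at 6.00 h, X makes up 65.1%, and I put that share on the J delta has used, which gives me X at 62.3%. The making rate over the losing rate, p times f squared over κ times X, is then 0.146, the feed ratio. Its top goes with f squared, so the making side shrinks as delta runs on.

The J charge is the other setting. By hand I expect little change in X at one time while Q covers the J, and the runs read that way: at 6.00 h X reads 63.6%, 63.7% and 62.8% for J from 0.32 M to 0.38 M, with a scatter of 0.5 percentage points. Alpha has more excess Q than cedar, and X and E together already read 97.8% of cedar's J at 6.00 h, so I take alpha's feed ratio as near zero. Carrying cedar's last X forward at κ gives 15.3% at 25 h. In my reckoning delta leads.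

The forecast also names delta, with 63.3% (61% to 65.5%) for delta and 15.5% (12.5% to 19%) for alpha, on the ground that “X then decays to E at a rate proportional to X, independent of charge and of remaining Q”. My delta figure sits lower than the forecast's.

The winner in the flask is delta: X is 61.9% in delta and 13.5% in alpha.

    J + Q → X + D (k = 0.154 M⁻¹ min⁻¹)
    X → E (k = 0.00136 min⁻¹)
    E + D → L (k = 9.44 × 10⁻⁴ M⁻¹ min⁻¹)

I reckoned the feed ratio for delta at 0.146; the flask has 0.133 at 6.00 h, below one. In the neighbouring flask, delta with J raised to 0.70 M, Q is the limiting reagent and stands at 0% at 6.00 h, so the feed ratio there is zero. Counting that flask's X as made at the start, Q's charge covers 58.6% of the J, and κ over that time leaves 37.3%. That flask holds 36.6% X, with 41% of its J still there.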